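**Strategy.** Ring A is disconnected at C4–C5. C4 is quaternary, carries the C19 carboxyl and adjoins ring-fusion carbon C5, so C4 maps onto the β-carbon of a ketene dithioacetal and C5 onto the γ-terminus of a ring B silyl dienol ether of the C8 ketone. One anodic oxidation in methanol joins these two nucleophilic carbons, closes ring A, sets C4 and C5 (cis fusion), delivers C19 at the acid oxidation level and leaves ring B as the C6=C7–C8=O enone. The precursor is a monocyclic 1-silyloxycyclohexa-1,3-diene (ring B) carrying the C10 methyl, a C1–C3 tether on C10 that ends in the ketene dithioacetal, and the C9 allylic side chain.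

Key step: step 9

Remark on the chemistry: the target is the cis-fused (5β-H) labdane (4S,5S,9S,10R,13R). The key-step structures agree with it at C4, C5, C9 and C10 and were kept. The only change is a TBDPS instead of a TBS ether on the side chain, so that it survives the acid that unmasks the methyl ketone. Labdane numbering is used for all intermediates.

**Step 1**
Reactants: 1 2-methyl-2-vinyloxirane (isoprene monoxide, racemic)
Product: 2 (E)-4-chloro-2-methylbut-2-en-1-ol
Conditions: TiCl4, CH2Cl2, −85 °C; then 1 M HCl
Reagents that add atoms: titanium tetrachloride, Cl[Ti](Cl)(Cl)Cl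
Why: Titanium tetrachloride opens the vinyl epoxide in an SN2′ sense (conjugate opening of a vinyl oxirane), so chloride enters at the vinyl terminus and the E trisubstituted alkene forms as the former stereocentre becomes sp2.

**Step 2**
Reactants: 2 (E)-4-chloro-2-methylbut-2-en-1-ol
Product: 3 (E)-tert-butyl[(4-chloro-2-methylbut-2-en-1-yl)oxy]diphenylsilane
Conditions: TBDPSCl, imidazole, CH2Cl2, 0 °C → rt
Reagents that add atoms: tert-butylchlorodiphenylsilane, CC(C)(C)[Si](Cl)(c1ccccc1)c1ccccc1
Why: Imidazole-promoted silylation of the primary alcohol is routine, and the TBDPS ether should survive the later aqueous acid, organolithium, anodic and Lewis-acid steps.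

**Step 3**
Reactants: 3 (E)-tert-butyl[(4-chloro-2-methylbut-2-en-1-yl)oxy]diphenylsilane
Product: 4 (E)-tert-butyl[(4-iodo-2-methylbut-2-en-1-yl)oxy]diphenylsilane
Conditions: NaI, acetone, rt, dark
Reagents that add atoms: sodium iodide, [Na+].[I-]
Why: Finkelstein exchange (SN2) converts the allylic chloride into the more reactive allylic iodide needed to alkylate a hindered enolate.

**Step 4**
Reactants: 5 2-(3-chloropropyl)-2-methyl-1,3-dioxolane, 6 3-methylcyclohex-2-en-1-one
Product: 9 (R)-trimethyl({3-methyl-3-[3-(2-methyl-1,3-dioxolan-2-yl)propyl]cyclohex-1-en-1-yl}oxy)silane (C8–OTMS, C8=C9), via Grignard reagent 7 (not isolated), via magnesium enolate 8 (not isolated)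
Conditions: Mg, THF, 50 °C; then 6, Cu(OTf)2 (3 mol %), chiral imidazolinium salt (NHC precursor, 4 mol %), Et2O, −10 °C; then TMSCl, Et3N, DMPU, 0 °C
Reagents that add atoms: chlorotrimethylsilane, C[Si](C)(C)Cl
Why: Copper/NHC-catalysed asymmetric conjugate addition of primary alkyl Grignard reagents to 3-methylcyclohexenone is an established route to β-quaternary ketones, the ligand enantiomer being chosen so that C10 forms with R configuration, and O-silylation of the magnesium enolate stores the C8=C9 enolate regiochemistry.

**Step 5**
Reactants: 9 (R)-TMS enol ether, 4 (E)-allylic iodide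
Product: 12 2-[(E)-4-(tert-butyldiphenylsilyloxy)-3-methylbut-2-enyl]-3-methyl-3-(4-oxopentyl)cyclohexan-1-one with the C9 side chain cis to the C10 methyl and C10 as in 9, via lithium enolate 10 (not isolated), via ketal ketone 11 (not isolated)
Conditions: MeLi, THF, 0 °C; then 4, DMPU, −78 → −20 °C; then 1 M HCl, THF, 0 °C → rt, 30 min
Reagents that add atoms: water, O
Why: Methyllithium cleavage of the silyl enol ether gives the regiodefined lithium enolate, which should be alkylated by the allylic iodide anti to the larger C10 substituent (the tether), placing the side chain cis to the C10 methyl with moderate selectivity (minor C9 epimer removed by chromatography), and brief cold aqueous acid then hydrolyses the dioxolane much faster than it enolises C9.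

**Step 6**
Reactants: 12 diketone, 13 2-(trimethylsilyl)-1,3-dithiane
Product: 15 2-[(E)-4-(tert-butyldiphenylsilyloxy)-3-methylbut-2-enyl]-3-[4-(1,3-dithian-2-ylidene)pentyl]-3-methylcyclohexan-1-one (C9 and C10 as in 12), via lithiated silyldithiane 14 (not isolated)
Conditions: 13, n-BuLi, THF, −20 °C; then 12, −78 → 0 °C
Reagents that add atoms: none
Why: Peterson olefination with 2-lithio-2-trimethylsilyl-1,3-dithiane should convert the unhindered methyl ketone into the tetrasubstituted ketene dithioacetal, while the ring ketone is shielded by the adjacent tertiary C9 and quaternary C10.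

**Step 7**
Reactants: 15 ketene dithioacetal ketone
Product: 17 6-[(E)-4-(tert-butyldiphenylsilyloxy)-3-methylbut-2-enyl]-5-[4-(1,3-dithian-2-ylidene)pentyl]-5-methylcyclohex-2-en-1-one (C8=O, C6=C7; C9 and C10 as in 12), via lithium enolate 16 (not isolated)
Conditions: LDA, THF, −78 °C; then N-tert-butylbenzenesulfinimidoyl chloride, −78 °C
Reagents that add atoms: none
Why: Kinetic deprotonation at the less hindered C7 followed by Mukaiyama dehydrogenation of the enolate with the sulfinimidoyl chloride introduces the C6=C7 double bond at −78 °C without palladium or a peroxide oxidant, which the ketene dithioacetal would not tolerate, and leaves C9 untouched.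

**Step 8**
Reactants: 17 enone
Product: 18 ring B TBS dienol ether (C8(OTBS)=C7–C6=C5) with the C10 methyl, the C10 tether ending in the 1,3-dithian-2-ylidene and the C9 (E)-4-(TBDPS-oxy)-3-methylbut-2-enyl chain cis to the C10 methyl
Conditions: TBSOTf, i-Pr2NEt, CH2Cl2, −78 → 0 °C
Reagents that add atoms: tert-butyldimethylsilyl trifluoromethanesulfonate, CC(C)(C)[Si](C)(C)OS(=O)(=O)C(F)(F)F
Why: Soft enolisation of the O-silylated enone with a hindered amine should remove a C5 proton in preference to the tertiary C9–H, which is flanked by the silyloxy group, the side chain and the quaternary C10, and so give the through-conjugated silyl dienol ether with C9 intact.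

**Step 9**
Reactants: 18 ring B TBS dienol ether with C10-tethered ketene dithioacetal
Product: 19 cis-fused 8-oxo-6-ene decalin with C19 as the 2-methoxy-1,3-dithian-2-yl group (C19 cis to C5–H and to the C10 methyl, C18 methyl on the opposite face, side chain unchanged)
Conditions: RVC anode, Pt cathode, undivided cell, constant current (8 mA, 2.2 F/mol), LiClO4 (0.1 M), 2,6-lutidine, MeOH/THF (3:7), rt
Reagents that add atoms: methanol, CO
Why: Proposed new method: anodic removal of one electron from the electron-rich π-system gives a radical cation in which C4 bonds to the dienol γ-carbon C5, after which the sulfur-stabilised C19 radical is oxidised again and trapped by methanol and the C8 silyloxycarbenium ion loses its silyl group to methanol, leaving the C6=C7–C8=O enone. The closest known reaction type is the anodic coupling of ketene dithioacetal radical cations with enol ether nucleophiles to form quaternary carbons in six-membered rings; the use of the γ-terminus of a dienol ether is the extension proposed here, and it is expected because the tether can reach C5 (six-membered ring) but not C7 (eight-membered ring). Ring A closes in a 6-exo-trig mode with respect to both the C4=C19 and the C5=C6 double bonds, through a chair. C5 is set stereoelectronically: the new bond must form along the π-axis of ring B, that is axial to ring B, and only a pseudo-equatorial C10–C1 bond can deliver C4 there, anti to the pseudo-axial C10 methyl, which gives the cis fusion. C4 is set by allylic 1,3-strain in the tetrasubstituted ketene dithioacetal, which keeps C19 equatorial on the forming chair and therefore on the face of C5–H, with the C18 methyl axial. The step needs chemoselective oxidation in the presence of the side-chain alkene and silyl ether, which the much lower oxidation potentials of the ketene dithioacetal and dienol ether secure, and C4 approaches the ring B face on which C9 carries only hydrogen.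

**Step 10**
Reactants: 19 methoxy dithiane orthoester
Product: 20 methyl ester of the cis-fused 8-oxo-6-ene decalin (C19 = CO2Me)
Conditions: HgCl2, CaCO3, MeCN/H2O (4:1), rt
Reagents that add atoms: water, O
Why: Thiophilic mercury(II) opens the S,S,O-orthoester and water collapses the resulting oxocarbenium ion to the methyl ester (known hydrolysis of orthothioesters), which removes sulfur before the titanium and peroxide steps.

**Step 11**
Reactants: 20 enone methyl ester
Product: 22 cis-fused 8-oxo decalin methyl ester (saturated ketone), via lithium enolate 21 (not isolated)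
Conditions: L-Selectride, THF, −78 °C; then aq. NH4Cl
Reagents that add atoms: none
Why: L-Selectride adds hydride in a 1,4-sense to cyclohexenones that are unsubstituted at the β-carbon (conjugate reduction), and protonation of the C7=C8 enolate at C7 gives the ketone without touching C9.

**Step 12**
Reactants: 22 saturated ketone
Product: 23 8(17)-methylene compound (exocyclic C8=CH2, methyl ester, TBDPS ether)
Conditions: Zn, CH2Br2, TiCl4, THF (preformed reagent); CH2Cl2, 0 °C → rt
Reagents that add atoms: dibromomethane, BrCBr
Why: Non-basic Lombardo methylenation converts the hindered, epimerisable C8 ketone into the exocyclic alkene and is selective for ketones over esters.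

**Step 13**
Reactants: 23 TBDPS ether
Product: 24 (E)-allylic alcohol (C14–OH, C12=C13)
Conditions: TBAF, THF, 0 °C → rt
Reagents that add atoms: none
Why: Fluoride cleaves the silyl ether; no base-sensitive stereocentre remains, since C9 is now allylic and not α to a carbonyl.

**Step 14**
Reactants: 24 allylic alcohol
Product: 25 (12S,13S)-12,13-epoxy-14-ol
Conditions: Ti(OiPr)4 (10 mol %), L-(+)-diethyl tartrate (12 mol %), t-BuOOH, 4 Å MS, CH2Cl2, −20 °C
Reagents that add atoms: tert-butyl hydroperoxide, CC(C)(C)OO
Why: Sharpless asymmetric epoxidation of the 2-methyl-substituted primary allylic alcohol is reagent-controlled, the L-(+)-tartrate giving the (2S)-type epoxide whose C13–O bond has the configuration needed for 13R in the target, and the isolated 1,1-disubstituted C8=C17 alkene does not react.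

**Step 15**
Reactants: 25 epoxy alcohol
Product: 26 13,14-diol (tertiary C13–OH, primary C14–OH, C12 now CH2)
Conditions: LiBH4, Ti(OiPr)4, toluene/THF, 0 °C → rt
Reagents that add atoms: none
Why: Titanium-assisted borohydride reduction of 2,3-epoxy alcohols delivers hydride to C3 (here C12, the less substituted epoxide carbon), so the C13–O bond is retained, and the neopentyl C19 methyl ester is too hindered to be reduced by LiBH4 at room temperature.

**Step 16**
Reactants: 26 diol
Product: 27 13-hydroxy-14-aldehyde
Conditions: SO3·pyridine, DMSO, i-Pr2NEt, CH2Cl2, 0 °C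
Reagents that add atoms: none
Why: Parikh–Doering oxidation converts the primary alcohol into the aldehyde, while the tertiary alcohol cannot be oxidised and C13 has no hydrogen to epimerise.

**Step 17**
Reactants: 27 α-hydroxy aldehyde
Product: 28 methyl (4S,5S,9S,10R,13R)-13-hydroxylabda-8(17),14-dien-19-oate
Conditions: Ph3PCH3Br, KHMDS, THF, 0 °C → rt (3 equiv ylide)
Reagents that add atoms: methyltriphenylphosphonium bromide, C[P+](c1ccccc1)(c1ccccc1)c1ccccc1.[Br-]
Why: Wittig methylenation of the aldehyde installs C15, with excess ylide absorbing the tertiary hydroxyl proton and the hindered ester left alone.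

**Step 18**
Reactants: 28 hydroxy methyl ester
Product: 29 (4S,5S,9S,10R,13R)-13-hydroxylabda-8(17),14-dien-19-oic acid
Conditions: EtSNa, DMF, 90 °C; then 1 M HCl to pH 3
Reagents that add atoms: none
Why: SN2 demethylation by thiolate attacks the unhindered methyl carbon and is the standard way to cleave neopentyl methyl esters that resist saponification.

**Step 19**
Reactants: 29 hydroxy acid
Product: 31 (4S,5S,9S,10R,13R)-13-acetoxylabda-8(17),14-dien-19-oic acid (target), via mixed anhydride 30 (not isolated)
Conditions: Ac2O, Et3N, DMAP, CH2Cl2, rt → 35 °C; then aq. NaHCO3/THF, rt; acidify to pH 4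
Reagents that add atoms: acetic anhydride, CC(=O)OC(C)=O
Why: DMAP-catalysed acetylation is known to esterify tertiary allylic alcohols of the linalool type, and the acetic mixed anhydride formed at C19 is hydrolysed by bicarbonate at the acetyl carbonyl while the tertiary acetate survives.

**Compound list**

1 | 2-methyl-2-vinyloxirane (isoprene monoxide, racemic) | CC1(CO1)C=C | starting material
2 | (E)-4-chloro-2-methylbut-2-en-1-ol | OC/C(C)=C/CCl | intermediate
3 | (E)-tert-butyl[(4-chloro-2-methylbut-2-en-1-yl)oxy]diphenylsilane | CC(C)(C)[Si](c1ccccc1)(c1ccccc1)OC/C(C)=C/CCl | intermediate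
4 | (E)-tert-butyl[(4-iodo-2-methylbut-2-en-1-yl)oxy]diphenylsilane | CC(C)(C)[Si](c1ccccc1)(c1ccccc1)OC/C(C)=C/CI | intermediate
5 | 2-(3-chloropropyl)-2-methyl-1,3-dioxolane | CC1(CCCCl)OCCO1 | starting material
6 | 3-methylcyclohex-2-en-1-one | CC1=CC(=O)CCC1 | starting material
7 | [3-(2-methyl-1,3-dioxolan-2-yl)propyl]magnesium chloride (not isolated) | CC1(CCC[Mg]Cl)OCCO1 | intermediate
8 | chloromagnesium enolate of the (R)-conjugate adduct (not isolated) | Cl[Mg]OC1=C[C@@](C)(CCCC2(C)OCCO2)CCC1 | intermediate
9 | (R)-trimethyl({3-methyl-3-[3-(2-methyl-1,3-dioxolan-2-yl)propyl]cyclohex-1-en-1-yl}oxy)silane | C[Si](C)(C)OC1=C[C@@](C)(CCCC2(C)OCCO2)CCC1 | intermediate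
10 | lithium enolate of the (R)-conjugate adduct (not isolated) | [Li]OC1=C[C@@](C)(CCCC2(C)OCCO2)CCC1 | intermediate
11 | C9-alkylated ketal ketone, side chain cis to C10 methyl (not isolated) | CC(C)(C)[Si](c1ccccc1)(c1ccccc1)OC/C(C)=C/C[C@H]1C(=O)CCC[C@]1(C)CCCC2(C)OCCO2 | intermediate
12 | 2-[(E)-4-(tert-butyldiphenylsilyloxy)-3-methylbut-2-enyl]-3-methyl-3-(4-oxopentyl)cyclohexan-1-one, side chain cis to C10 methyl | CC(C)(C)[Si](c1ccccc1)(c1ccccc1)OC/C(C)=C/C[C@H]1C(=O)CCC[C@]1(C)CCCC(C)=O | intermediate
13 | 2-(trimethylsilyl)-1,3-dithiane | C[Si](C)(C)C1SCCCS1 | starting material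
14 | 2-lithio-2-(trimethylsilyl)-1,3-dithiane (not isolated) | [Li]C1([Si](C)(C)C)SCCCS1 | intermediate
15 | ring ketone with C10-tethered ketene dithioacetal | CC(C)(C)[Si](c1ccccc1)(c1ccccc1)OC/C(C)=C/C[C@H]1C(=O)CCC[C@]1(C)CCCC(C)=C2SCCCS2 | intermediate
16 | C7=C8 lithium enolate of 15 (not isolated) | CC(C)(C)[Si](c1ccccc1)(c1ccccc1)OC/C(C)=C/C[C@H]1C(O[Li])=CCC[C@]1(C)CCCC(C)=C2SCCCS2 | intermediate
17 | ring B enone (C8=O, C6=C7) with C10-tethered ketene dithioacetal | CC(C)(C)[Si](c1ccccc1)(c1ccccc1)OC/C(C)=C/C[C@H]1C(=O)C=CC[C@]1(C)CCCC(C)=C2SCCCS2 | intermediate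
18 | ring B TBS dienol ether with C10-tethered ketene dithioacetal and C9 allylic side chain (key-step precursor) | CC(C)(C)[Si](c1ccccc1)(c1ccccc1)OC/C(C)=C/C[C@H]1C(O[Si](C)(C)C(C)(C)C)=CC=C[C@]1(C)CCCC(C)=C2SCCCS2 | intermediate
19 | cis-fused 8-oxo-6-ene decalin, C19 as 2-methoxy-1,3-dithian-2-yl (key-step product) | CC(C)(C)[Si](c1ccccc1)(c1ccccc1)OC/C(C)=C/C[C@H]1C(=O)C=C[C@H]2[C@]1(C)CCC[C@]2(C)C3(OC)SCCCS3 | intermediate
20 | cis-fused 8-oxo-6-ene decalin C19 methyl ester | CC(C)(C)[Si](c1ccccc1)(c1ccccc1)OC/C(C)=C/C[C@H]1C(=O)C=C[C@H]2[C@]1(C)CCC[C@]2(C)C(=O)OC | intermediate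
21 | C7=C8 lithium enolate from conjugate reduction (not isolated) | CC(C)(C)[Si](c1ccccc1)(c1ccccc1)OC/C(C)=C/C[C@H]1C(O[Li])=CC[C@H]2[C@]1(C)CCC[C@]2(C)C(=O)OC | intermediate
22 | cis-fused 8-oxo decalin C19 methyl ester | CC(C)(C)[Si](c1ccccc1)(c1ccccc1)OC/C(C)=C/C[C@H]1C(=O)CC[C@H]2[C@]1(C)CCC[C@]2(C)C(=O)OC | intermediate
23 | 8(17)-methylene C19 methyl ester, TBDPS ether | CC(C)(C)[Si](c1ccccc1)(c1ccccc1)OC/C(C)=C/C[C@H]1C(=C)CC[C@H]2[C@]1(C)CCC[C@]2(C)C(=O)OC | intermediate
24 | (E)-allylic alcohol (C14–OH) | OC/C(C)=C/C[C@H]1C(=C)CC[C@H]2[C@]1(C)CCC[C@]2(C)C(=O)OC | intermediate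
25 | (12S,13S)-12,13-epoxy-14-ol | OC[C@]3(C)O[C@H]3C[C@H]1C(=C)CC[C@H]2[C@]1(C)CCC[C@]2(C)C(=O)OC | intermediate
26 | 13,14-diol | OC[C@@](C)(CC[C@H]1C(=C)CC[C@H]2[C@]1(C)CCC[C@]2(C)C(=O)OC)O | intermediate
27 | 13-hydroxy-14-aldehyde | O=C[C@@](C)(CC[C@H]1C(=C)CC[C@H]2[C@]1(C)CCC[C@]2(C)C(=O)OC)O | intermediate
28 | methyl (4S,5S,9S,10R,13R)-13-hydroxylabda-8(17),14-dien-19-oate | C=C[C@@](C)(CC[C@H]1C(=C)CC[C@H]2[C@]1(C)CCC[C@]2(C)C(=O)OC)O | intermediate
29 | (4S,5S,9S,10R,13R)-13-hydroxylabda-8(17),14-dien-19-oic acid | C=C[C@@](C)(CC[C@H]1C(=C)CC[C@H]2[C@]1(C)CCC[C@]2(C)C(=O)O)O | intermediate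
30 | 13-acetate C19 acetic mixed anhydride (not isolated) | C=C[C@@](C)(CC[C@H]1C(=C)CC[C@H]2[C@]1(C)CCC[C@]2(C)C(=O)OC(C)=O)OC(C)=O | intermediate
31 | (4S,5S,9S,10R,13R)-13-acetoxylabda-8(17),14-dien-19-oic acid (cis-fused, CNP0230281.1) | C=C[C@@](C)(CC[C@H]1C(=C)CC[C@H]2[C@]1(C)CCC[C@]2(C)C(=O)O)OC(C)=O | target

**Totals.** Total step count: 19. Longest linear sequence: 18 steps (steps 1–3, then 5–19). The ring B line from 5 and 6 is 16 steps.

**Steps most likely to fail**

Step 9 (bears the label). What may go wrong: the radical cation is trapped by methanol or over-oxidised before the C4–C5 bond forms, or the dienol ether is merely desilylated back to 17. The fallback sets out from 17 and returns at 19. It inverts the polarity of the ketene dithioacetal chemically instead of electrochemically. Enone 17 is oxidised at sulfur (mCPBA, 1 equiv, CH2Cl2, −78 °C) to the ketene dithioacetal monoxide F1. This is silylated as in step 8 to the dienol ether S-oxide F2. Activation of the sulfoxide with Tf2O and 2,6-di-tert-butylpyridine at −78 °C makes C4 electrophilic, and the dienol γ-carbon C5 adds to it (additive Pummerer reaction of ketene dithioacetal monoxides with π-nucleophiles, a known reaction type). Methanol then quenches the resulting 1,3-dithian-2-ylium ion to give 19.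

Step 8. What may go wrong: deprotonation at C9 instead of C5, which gives the cross-conjugated dienol ether and erases the C9 configuration. The fallback sets out from 17 and returns at 18 without a new isolated compound. The dienolate is generated with the iron(III)-catalysed Grignard base (FeCl3 cat., MeMgBr, Et2O, −20 °C), a known dienolisation that gives through-conjugated dienolates of cyclohexenones even when α′-hydrogens are present. It is then silylated on oxygen (TBSOTf, Et3N, DMPU) to 18.

Step 5. What may go wrong: poor facial selectivity in the enolate alkylation, because the C10 methyl and the C10 tether differ little in size, or sluggish alkylation of the hindered enolate with competing proton transfer. The fallback sets out from 3 and 9 and returns at 11. It places C9 under catalyst control by palladium-catalysed asymmetric allylic alkylation. Chloride 3 is converted by acetate displacement (KOAc, DMF, 60 °C) into the allylic acetate F3. Methanolysis (K2CO3, MeOH) gives the allylic alcohol F4, and methyl chloroformate/pyridine gives the allylic methyl carbonate F5. Tsuji–Trost allylation of silyl enol ether 9 with F5 (Pd2(dba)3, chiral diphosphine or phosphinooxazoline ligand of the matched hand, THF) attacks the less hindered π-allyl terminus and gives ketal ketone 11. The acid treatment of step 5 then converts 11 into 12.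

**Further compounds**

F1 | step 9 | ketene dithioacetal monoxide of enone 17 (2-alkylidene-1,3-dithiane 1-oxide, mixture at sulfur) | CC(C)(C)[Si](c1ccccc1)(c1ccccc1)OC/C(C)=C/C[C@H]1C(=O)C=CC[C@]1(C)CCCC(C)=C2SCCCS2=O
F2 | step 9 | TBS dienol ether S-oxide (S-oxide of 18, mixture at sulfur) | CC(C)(C)[Si](c1ccccc1)(c1ccccc1)OC/C(C)=C/C[C@H]1C(O[Si](C)(C)C(C)(C)C)=CC=C[C@]1(C)CCCC(C)=C2SCCCS2=O
F0 | step 8 | none | none
F3 | step 5 | (E)-4-(tert-butyldiphenylsilyloxy)-3-methylbut-2-en-1-yl acetate | CC(=O)OC/C=C(\C)CO[Si](c1ccccc1)(c1ccccc1)C(C)(C)C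
F4 | step 5 | (E)-4-(tert-butyldiphenylsilyloxy)-3-methylbut-2-en-1-ol | OC/C=C(\C)CO[Si](c1ccccc1)(c1ccccc1)C(C)(C)C
F5 | step 5 | (E)-4-(tert-butyldiphenylsilyloxy)-3-methylbut-2-en-1-yl methyl carbonate | COC(=O)OC/C=C(\C)CO[Si](c1ccccc1)(c1ccccc1)C(C)(C)C
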